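**Retrosynthetic overview**

1. Target ⇒ primary alcohol (butanoylation) ⇒ tricyclic β-lactone aldehyde (aldehyde reduction).
2. Tricyclic aldehyde ⇒ acrolein + a β-lactone-bearing 1,6-enyne: enyne ring-closing metathesis closes ring B (five-membered) as a 1-(1-alkylethenyl)cyclopentene, which is trapped in the same flask by an amine-catalysed Diels–Alder reaction that closes ring A (six-membered), makes the tetrasubstituted C7=C7a alkene and sets C3a and C4.
3. Enyne β-lactone ⇒ pent-4-ynoyl chloride + acrolein by an alkaloid-catalysed ketene–aldehyde cyclocondensation (sets C2 and C3, cis).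
4. Pentynoate ⇒ tert-butyl acrylate + (1R)-1-ethynyl-1,3,3-trimethylcyclohexane ⇒ Claisen aldehyde (hydrogenation, aldehyde-to-alkyne).
5. Quaternary centre ⇒ Claisen rearrangement of the vinyl ether of (R)-isophorol (1,3-chirality transfer) ⇒ CBS reduction of isophorone. Ring order: cyclohexane (from isophorone) → β-lactone → ring B then ring A in one operation.

Assumption: O-trimethylsilylquinidine is taken as the cinchona catalyst that gives the (3S,4R)-lactone; its pseudo-enantiomer O-trimethylsilylquinine is used instead if the sense of induction is the opposite.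

Labels: the carbocycle of the target is numbered as 1H-indene. C1 is CH2, C2 the lactone α-carbon, C3 the lactone O-bearing carbon, C3a the sp3 ring-fusion CH, C4 the CH bearing the CH2O group, C5 and C6 are CH2, C7 the alkene carbon bearing the cyclohexyl group, C7a the sp2 ring-fusion carbon. The target is (2S,3R,3aS,4R) with a (1R)-cyclohexyl centre.

**Route**

Step 1
Reactants: 1 isophorone
Product: 2 (1R)-3,5,5-trimethylcyclohex-2-en-1-ol
Conditions: (S)-2-methyl-CBS-oxazaborolidine (10 mol%), BH3·SMe2, THF, −20 °C; MeOH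
Reagents that add atoms: none
Why: Corey–Bakshi–Shibata reduction, in which the alkenyl carbon acts as the large group, so hydride adds 1,2 to one carbonyl face and the (S)-catalyst gives the (R)-allylic alcohol.

Step 2
Reactants: 2 (1R)-3,5,5-trimethylcyclohex-2-en-1-ol; 3 ethyl vinyl ether
Product: 5 2-[(1R)-1,5,5-trimethylcyclohex-2-en-1-yl]acetaldehyde, via allyl vinyl ether 4 (not isolated)
Conditions: Hg(OAc)2 (10 mol%), neat ethyl vinyl ether, sealed tube, 40 °C then 190 °C
Reagents that add atoms: ethyl vinyl ether, C=COCC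
Why: Hg(OAc)2-catalysed vinyl ether exchange followed by thermal Claisen rearrangement ([3,3]-sigmatropic); the new C–C bond forms on the ring face from which the C–O bond leaves, so the (R)-carbinol centre is transferred to the (R)-quaternary centre.

Step 3
Reactants: 5 2-[(1R)-1,5,5-trimethylcyclohex-2-en-1-yl]acetaldehyde
Product: 6 2-[(1R)-1,3,3-trimethylcyclohexyl]acetaldehyde
Conditions: H2 (1 atm), Pd/C (10% palladium on carbon), EtOAc, rt
Reagents that add atoms: none
Why: Heterogeneous catalytic hydrogenation of the only C=C bond, done here so that no later alkene has to be told apart from the tetrasubstituted one; the aldehyde and the quaternary centre are untouched.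

Step 4
Reactants: 6 2-[(1R)-1,3,3-trimethylcyclohexyl]acetaldehyde
Product: 8 (1R)-1-ethynyl-1,3,3-trimethylcyclohexane, via enol phosphate 7 (not isolated)
Conditions: LiN(iPr)2 (LDA), THF, −78 °C; ClP(O)(OEt)2; then LDA (2.3 equiv), −78 °C to rt; H2O
Reagents that add atoms: none
Why: Aldehyde-to-alkyne dehydration through the enol phosphate (Negishi-type β-elimination with LDA); the adjacent carbon is quaternary, so no allene can form and the stereocentre is not touched.

Step 5
Reactants: 8 (1R)-1-ethynyl-1,3,3-trimethylcyclohexane; 9 tert-butyl acrylate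
Product: 10 tert-butyl 5-[(1R)-1,3,3-trimethylcyclohexyl]pent-4-ynoate
Conditions: Pd(OAc)2 (5 mol%), PMe3 (20 mol%), toluene, 60 °C
Reagents that add atoms: tert-butyl acrylate, C=CC(=O)OC(C)(C)C
Why: Palladium-catalysed conjugate addition of a terminal alkyne C–H bond to an acrylate (hydroalkynylation) gives the γ,δ-alkynoate directly; the tert-alkyl group lies on the far side of the triple bond from the reacting C–H.

Step 6
Reactants: 10 tert-butyl 5-[(1R)-1,3,3-trimethylcyclohexyl]pent-4-ynoate; 11 acrolein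
Product: 13 (3S,4R)-4-ethenyl-3-{3-[(1R)-1,3,3-trimethylcyclohexyl]prop-2-yn-1-yl}oxetan-2-one, via acid chloride 12 (not isolated)
Conditions: SOCl2, CH2Cl2, rt, evaporate; then acrolein, O-trimethylsilylquinidine (10 mol%), LiClO4, iPr2NEt, CH2Cl2/Et2O, −78 °C
Reagents that add atoms: acrolein, C=CC=O
Why: SOCl2 converts the tert-butyl ester directly into the acid chloride, and the cinchona alkaloid/LiClO4 acyl halide–aldehyde cyclocondensation (Wynberg–Nelson formal ketene–aldehyde [2+2] through an ammonium enolate aldol–lactonisation in a lithium-bridged closed transition state) gives the cis-3,4-disubstituted β-lactone with catalyst-controlled (3S,4R) configuration, which becomes C2 and C3.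

Step 7
Reactants: 13 (3S,4R)-4-ethenyl-3-{3-[(1R)-1,3,3-trimethylcyclohexyl]prop-2-yn-1-yl}oxetan-2-one; 11 acrolein
Product: 15 (2S,3R,3aS,4R)-4-formyl-3-hydroxy-7-[(1R)-1,3,3-trimethylcyclohexyl]-2,3,3a,4,5,6-hexahydro-1H-indene-2-carboxylic acid 2,3-lactone, via dienyl lactone 14 (not isolated)
Conditions: second-generation Grubbs catalyst RuCl2(=CHPh)(PCy3)(H2IMes) (5 mol%), ethene (1 atm), toluene, 60 °C; purge with Ar, 4 °C, then acrolein (3 equiv), (S)-2-{bis[3,5-bis(trifluoromethyl)phenyl][(triethylsilyl)oxy]methyl}pyrrolidine (10 mol%), CF3CO2H (20 mol%)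
Reagents that add atoms: acrolein, C=CC=O
Why: Tandem ring-closing enyne metathesis/Diels–Alder reaction: the ruthenium methylidene (kept alive by ethene, net isomerisation) adds to the alkyne at its unhindered carbon and closes ring B onto the vinyl group to give the 1-(1-alkylethenyl)cyclopentene 14; its iminium-catalysed [4+2] with acrolein then closes ring A and forms the C7=C7a alkene with ortho/para regiochemistry, the diene reacting on the face opposite the cis-fused lactone (sets C3a) and the (S)-amine leaving open the Si face of the acrolein α-carbon (sets C4 as R), a pairing that is the exo transition state and gives the trans C3a/C4 relationship.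

Step 8
Reactants: 15 (2S,3R,3aS,4R)-4-formyl-3-hydroxy-7-[(1R)-1,3,3-trimethylcyclohexyl]-2,3,3a,4,5,6-hexahydro-1H-indene-2-carboxylic acid 2,3-lactone
Product: 16 (2S,3R,3aS,4R)-3-hydroxy-4-(hydroxymethyl)-7-[(1R)-1,3,3-trimethylcyclohexyl]-2,3,3a,4,5,6-hexahydro-1H-indene-2-carboxylic acid 2,3-lactone
Conditions: NaBH4, THF/EtOH, −78 °C; AcOH quench (run directly on freshly filtered 15)
Reagents that add atoms: none
Why: Chemoselective hydride reduction, since at −78 °C NaBH4 reduces the aldehyde far faster than the β-lactone; immediate cold reduction also removes the epimerisable aldehyde before C4 can equilibrate.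

Step 9
Reactants: 16 (2S,3R,3aS,4R)-3-hydroxy-4-(hydroxymethyl)-7-[(1R)-1,3,3-trimethylcyclohexyl]-2,3,3a,4,5,6-hexahydro-1H-indene-2-carboxylic acid 2,3-lactone; 17 butanoyl chloride
Product: 18 (2S,3R,3aS,4R)-4-[(butanoyloxy)methyl]-3-hydroxy-7-[(1R)-1,3,3-trimethylcyclohexyl]-2,3,3a,4,5,6-hexahydro-1H-indene-2-carboxylic acid 2,3-lactone (target)
Conditions: butanoyl chloride, pyridine, CH2Cl2, 0 °C
Reagents that add atoms: butanoyl chloride, CCCC(Cl)=O
Why: Nucleophilic acyl substitution (O-acylation) of the only free hydroxyl group; the β-lactone is inert to pyridine at 0 °C and no stereocentre is involved.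

**Compound list**

1 | isophorone (3,5,5-trimethylcyclohex-2-en-1-one) | CC1=CC(=O)CC(C)(C)C1 | starting material
2 | (1R)-3,5,5-trimethylcyclohex-2-en-1-ol ((R)-isophorol) | O[C@H]1C=C(C)CC(C)(C)C1 | intermediate
3 | ethyl vinyl ether | C=COCC | starting material
4 | (3R)-3-(ethenyloxy)-1,5,5-trimethylcyclohex-1-ene (allyl vinyl ether, not isolated) | C=CO[C@H]1C=C(C)CC(C)(C)C1 | intermediate
5 | 2-[(1R)-1,5,5-trimethylcyclohex-2-en-1-yl]acetaldehyde | O=CC[C@]1(C)C=CCC(C)(C)C1 | intermediate
6 | 2-[(1R)-1,3,3-trimethylcyclohexyl]acetaldehyde | O=CC[C@]1(C)CCCC(C)(C)C1 | intermediate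
7 | diethyl 2-[(1R)-1,3,3-trimethylcyclohexyl]ethenyl phosphate (enol phosphate, E/Z mixture, not isolated) | CCOP(=O)(OCC)OC=C[C@]1(C)CCCC(C)(C)C1 | intermediate
8 | (1R)-1-ethynyl-1,3,3-trimethylcyclohexane | C#C[C@]1(C)CCCC(C)(C)C1 | intermediate
9 | tert-butyl acrylate | C=CC(=O)OC(C)(C)C | starting material
10 | tert-butyl 5-[(1R)-1,3,3-trimethylcyclohexyl]pent-4-ynoate | CC(C)(C)OC(=O)CCC#C[C@]1(C)CCCC(C)(C)C1 | intermediate
11 | acrolein | C=CC=O | starting material
12 | 5-[(1R)-1,3,3-trimethylcyclohexyl]pent-4-ynoyl chloride (acid chloride, not isolated) | O=C(Cl)CCC#C[C@]1(C)CCCC(C)(C)C1 | intermediate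
13 | (3S,4R)-4-ethenyl-3-{3-[(1R)-1,3,3-trimethylcyclohexyl]prop-2-yn-1-yl}oxetan-2-one | C=C[C@H]1OC(=O)[C@H]1CC#C[C@]2(C)CCCC(C)(C)C2 | intermediate
14 | (1S,5R)-3-{1-[(1R)-1,3,3-trimethylcyclohexyl]ethenyl}-6-oxabicyclo[3.2.0]hept-3-en-7-one (dienyl lactone, not isolated) | C=C([C@]1(C)CCCC(C)(C)C1)C2=C[C@H]3OC(=O)[C@H]3C2 | intermediate
15 | (2S,3R,3aS,4R)-4-formyl-3-hydroxy-7-[(1R)-1,3,3-trimethylcyclohexyl]-2,3,3a,4,5,6-hexahydro-1H-indene-2-carboxylic acid 2,3-lactone | O=C[C@@H]1CCC([C@]2(C)CCCC(C)(C)C2)=C2C[C@@H]3C(=O)O[C@@H]3[C@H]21 | intermediate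
16 | (2S,3R,3aS,4R)-3-hydroxy-4-(hydroxymethyl)-7-[(1R)-1,3,3-trimethylcyclohexyl]-2,3,3a,4,5,6-hexahydro-1H-indene-2-carboxylic acid 2,3-lactone | OC[C@@H]1CCC([C@]2(C)CCCC(C)(C)C2)=C2C[C@@H]3C(=O)O[C@@H]3[C@H]21 | intermediate
17 | butanoyl chloride | CCCC(Cl)=O | starting material
18 | (2S,3R,3aS,4R)-4-[(butanoyloxy)methyl]-3-hydroxy-7-[(1R)-1,3,3-trimethylcyclohexyl]-2,3,3a,4,5,6-hexahydro-1H-indene-2-carboxylic acid 2,3-lactone | CCCC(=O)OC[C@@H]1CCC([C@]2(C)CCCC(C)(C)C2)=C2C[C@@H]3C(=O)O[C@@H]3[C@H]21 | target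

**Step count and risks**

Total steps: 9. Longest linear sequence: 9 steps (from isophorone 1).

Steps most likely to fail:

Step 7 (tandem enyne metathesis/Diels–Alder). The alkyne carries a tert-alkyl group, and the dienyl β-lactone 14 is an allylic lactone that may not survive long in the pot. The fallback sets out from 13 and comes back at 15; it makes the two carbocycles on the ring-opened acid, in separate isolated operations, and closes the four-membered ring last. Lactone 13 is hydrolysed (LiOH, THF/H2O, 0 °C, acyl–oxygen cleavage) to (2S,3R)-3-hydroxy-2-{3-[(1R)-1,3,3-trimethylcyclohexyl]prop-2-yn-1-yl}pent-4-enoic acid F1. This robust substrate tolerates forcing metathesis (same ruthenium catalyst, ethene, higher loading and temperature) and gives, after isolation, (1S,2R)-2-hydroxy-4-{1-[(1R)-1,3,3-trimethylcyclohexyl]ethenyl}cyclopent-3-ene-1-carboxylic acid F2. The same amine-catalysed Diels–Alder reaction with acrolein, now anti to the cis hydroxyl and carboxyl groups, gives (2S,3R,3aS,4R)-4-formyl-3-hydroxy-7-[(1R)-1,3,3-trimethylcyclohexyl]-2,3,3a,4,5,6-hexahydro-1H-indene-2-carboxylic acid F3. Carboxyl activation (TsCl, pyridine, 0 °C) closes the β-lactone with retention at C3 and returns to 15.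

Step 6 (cyclocondensation with acrolein). A conjugated, polymerisable aldehyde is the least proven partner for this reaction. The fallback sets out from 12 and comes back at 13; it uses a saturated aldehyde and introduces the alkene afterwards. Acid chloride 12 is condensed under the same alkaloid/LiClO4 conditions with 3-(phenylselanyl)propanal to give (3S,4R)-4-[2-(phenylselanyl)ethyl]-3-{3-[(1R)-1,3,3-trimethylcyclohexyl]prop-2-yn-1-yl}oxetan-2-one F4. Oxidation (H2O2, pyridine, CH2Cl2, 0 °C to rt) and selenoxide syn-elimination unveil the vinyl group and give 13.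

Step 5 (palladium-catalysed alkyne–acrylate addition). The hindered alkyne may react slowly or oligomerise the acrylate. The fallback sets out from 8 and comes back at 12; it replaces the catalytic C–H addition by acetylide alkylation and oxidation. The lithium acetylide of 8 (n-BuLi, THF, −78 °C) opens oxetane in the presence of BF3·OEt2 to give 5-[(1R)-1,3,3-trimethylcyclohexyl]pent-4-yn-1-ol F5. Oxidation (TEMPO, PhI(OAc)2, MeCN/H2O) gives 5-[(1R)-1,3,3-trimethylcyclohexyl]pent-4-ynoic acid F6, and (COCl)2 with catalytic DMF gives acid chloride 12.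

Further compounds
F1 | step 7 | (2S,3R)-3-hydroxy-2-{3-[(1R)-1,3,3-trimethylcyclohexyl]prop-2-yn-1-yl}pent-4-enoic acid | C=C[C@@H](O)[C@H](CC#C[C@]1(C)CCCC(C)(C)C1)C(=O)O
F2 | step 7 | (1S,2R)-2-hydroxy-4-{1-[(1R)-1,3,3-trimethylcyclohexyl]ethenyl}cyclopent-3-ene-1-carboxylic acid | C=C([C@]1(C)CCCC(C)(C)C1)C2=C[C@@H](O)[C@H](C2)C(=O)O
F3 | step 7 | (2S,3R,3aS,4R)-4-formyl-3-hydroxy-7-[(1R)-1,3,3-trimethylcyclohexyl]-2,3,3a,4,5,6-hexahydro-1H-indene-2-carboxylic acid | O=C[C@@H]1CCC([C@]2(C)CCCC(C)(C)C2)=C2C[C@H](C(=O)O)[C@H](O)[C@H]21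
F4 | step 6 | (3S,4R)-4-[2-(phenylselanyl)ethyl]-3-{3-[(1R)-1,3,3-trimethylcyclohexyl]prop-2-yn-1-yl}oxetan-2-one | c1ccccc1[Se]CC[C@H]2OC(=O)[C@H]2CC#C[C@]3(C)CCCC(C)(C)C3
F5 | step 5 | 5-[(1R)-1,3,3-trimethylcyclohexyl]pent-4-yn-1-ol | OCCCC#C[C@]1(C)CCCC(C)(C)C1
F6 | step 5 | 5-[(1R)-1,3,3-trimethylcyclohexyl]pent-4-ynoic acid | OC(=O)CCC#C[C@]1(C)CCCC(C)(C)C1
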